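**Strategy.** Ring B of the 1-arylnaphthalene is cut at C4–C4a and C1–C8a, the two bonds that tie it to ring A at adjacent carbons. Because C8a lies next to the C8 methoxy group, ring A corresponds to a 3-methoxybenzyne carrying the C7 oxygen. In one operation the γ-dienolate of an aryl α-alkoxy enone (oxygen on C1, CH2 terminus C4) annulates this aryne and, after dehydration, delivers the fully substituted naphthalene with ring C already at the crowded C1 position. The precursors are an ortho-silyl aryl triflate made from vanillin and a MOM-protected enone made from acetoveratrone and acetaldehyde. The MOM ether then steers C3 formylation.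

Key step: step 9

Remark on numbering: the naphthalene is numbered C1 (ring C), C2 (O), C3 (CHO), C4 (H), C7 (O), C8 (OMe) throughout.

Remark on protecting groups (assumption): the C7 oxygen is carried as an isopropyl ether. It is inert to the two organolithium steps, is a poor metalation director and falls together with MOM to BCl3, whereas a benzyl ether would risk benzylic lithiation and Wittig rearrangement. The MOM group is kept after the annulation because it directs lithiation to C3, where electrophilic formylation of a 1-substituted 2-naphthol is sluggish.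

Remark on stereochemistry: 18, 19, 23, 26 and F2 are racemic or diastereomeric mixtures whose stereocentres are destroyed. The Z geometries drawn for enolates 17 and 21 and for F1 are chelate-based assumptions of no consequence. The target has no stereogenic element.

**Step 1**
Reactants: 1 vanillin (4-hydroxy-3-methoxybenzaldehyde)
Product: 2 4-isopropoxy-3-methoxybenzaldehyde
Conditions: i-PrBr, K2CO3, DMF, 60 °C
Reagents that add atoms: 2-bromopropane, CC(C)Br
Why: Williamson ether synthesis: the phenoxide formed by K2CO3 displaces bromide from the secondary halide in DMF, and the aldehyde is untouched.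

**Step 2**
Reactants: 2 4-isopropoxy-3-methoxybenzaldehyde
Product: 4 4-isopropoxy-3-methoxyphenol, via aryl formate 3 (not isolated)
Conditions: mCPBA, CH2Cl2, 0 °C → rt; aq. NaHCO3 wash; then K2CO3 (cat.), MeOH, rt
Reagents that add atoms: mCPBA (3-chloroperoxybenzoic acid), O=C(OO)c1cccc(Cl)c1
Why: Dakin-type Baeyer–Villiger oxidation: in the peracid adduct the electron-rich 4-alkoxyaryl group migrates in preference to hydrogen, and base-catalysed methanolysis of the resulting formate frees the phenol.

**Step 3**
Reactants: 4 4-isopropoxy-3-methoxyphenol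
Product: 5 4-isopropoxy-3-methoxyphenyl N-isopropylcarbamate
Conditions: i-PrNCO, Et3N (cat.), CH2Cl2, rt
Reagents that add atoms: isopropyl isocyanate, CC(C)N=C=O
Why: Carbamoylation: amine-catalysed addition of the phenol to the isocyanate gives the secondary carbamate that serves as metalation director and can later be removed under mild E1cB conditions.

**Step 4**
Reactants: 5 4-isopropoxy-3-methoxyphenyl N-isopropylcarbamate
Product: 9 4-isopropoxy-3-methoxy-2-(trimethylsilyl)phenyl N-isopropylcarbamate, via N-silyl carbamate 6 (not isolated), via aryllithium 7 (not isolated), via bis-silyl carbamate 8 (not isolated)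
Conditions: TBSOTf, TMEDA, Et2O, 0 °C → rt; n-BuLi, TMEDA, −78 °C; TMSCl, −78 °C → rt; aq. NaHSO4
Reagents that add atoms: chlorotrimethylsilane, C[Si](C)(C)Cl
Why: Directed ortho-metalation: after in situ N-silylation the O-carbamate and the C3 methoxy group together direct n-BuLi to the carbon between them, TMSCl traps the aryllithium at −78 °C before an anionic Fries shift can occur, the N-silyl group is hydrolysed on work-up, and the isopropyl ether is inert and a poor director.

**Step 5**
Reactants: 9 4-isopropoxy-3-methoxy-2-(trimethylsilyl)phenyl N-isopropylcarbamate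
Product: 11 4-isopropoxy-3-methoxy-2-(trimethylsilyl)phenyl trifluoromethanesulfonate, via silylphenol 10 (not isolated)
Conditions: DBU, Et2NH, MeCN, 40 °C; then PhNTf2, rt
Reagents that add atoms: N-phenylbis(trifluoromethanesulfonimide), O=S(=O)(N(c1ccccc1)S(=O)(=O)C(F)(F)F)C(F)(F)F
Why: E1cB carbamate cleavage followed by triflation: DBU expels isopropyl isocyanate (scavenged by Et2NH as a urea) and the liberated phenoxide is sulfonylated in the same flask by PhNTf2.

**Step 6**
Reactants: 12 3',4'-dimethoxyacetophenone (acetoveratrone)
Product: 14 2-hydroxy-1-(3,4-dimethoxyphenyl)ethan-1-one, via hydroxy acetal 13 (not isolated)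
Conditions: PhI(OAc)2, KOH, MeOH, 0 °C → rt; then 2 M HCl, THF, rt
Reagents that add atoms: water, O
Why: Hypervalent-iodine α-hydroxylation (Moriarty oxidation): the enolate is oxidised by trivalent iodine through a methoxy epoxide to the α-hydroxy dimethyl acetal, and dilute acid hydrolyses the acetal back to the ketone.

**Step 7**
Reactants: 14 2-hydroxy-1-(3,4-dimethoxyphenyl)ethan-1-one
Product: 15 1-(3,4-dimethoxyphenyl)-2-(methoxymethoxy)ethan-1-one
Conditions: MOMCl, i-Pr2NEt, CH2Cl2, 0 °C → rt
Reagents that add atoms: chloromethyl methyl ether, COCCl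
Why: Acetal (MOM) protection: the primary alcohol is alkylated by the oxocarbenium-type electrophile MOMCl in the presence of a hindered amine base that does not enolise the ketone appreciably.

**Step 8**
Reactants: 15 1-(3,4-dimethoxyphenyl)-2-(methoxymethoxy)ethan-1-one; 16 acetaldehyde
Product: 20 (Z)-1-(3,4-dimethoxyphenyl)-2-(methoxymethoxy)but-2-en-1-one, via lithium enolate 17 (not isolated), via lithium aldolate 18 (not isolated), via mesylate 19 (not isolated)
Conditions: LiN(SiMe3)2, THF, −78 °C; MeCHO, −78 °C; MsCl, −78 → 0 °C; then DBU, 0 °C → rt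
Reagents that add atoms: acetaldehyde, CC=O
Why: Directed aldol addition followed by mesylation and E1cB elimination (aldol condensation): the chelated lithium enolate adds to acetaldehyde, the aldolate is sulfonylated in situ and DBU eliminates to the conjugated enone, expected as the Z isomer with methyl anti to the aroyl group; the two stereocentres of 18 and 19 are formed unselectively and are destroyed, and either alkene isomer would give the same dienolate.

**Step 9**
Reactants: 20 (Z)-1-(3,4-dimethoxyphenyl)-2-(methoxymethoxy)but-2-en-1-one; 11 4-isopropoxy-3-methoxy-2-(trimethylsilyl)phenyl trifluoromethanesulfonate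
Product: 24 7-isopropoxy-1-(3,4-dimethoxyphenyl)-8-methoxy-2-(methoxymethoxy)naphthalene, via potassium dienolate 21 (not isolated), via aryne 22 (not isolated), via dihydronaphthalenol 23 (not isolated)
Conditions: KN(SiMe3)2, THF, −78 °C; then 11, CsF, 18-crown-6, THF, −78 °C → rt; aq. NH4Cl; then PPTS, 4 Å MS, CH2Cl2, rt
Reagents that add atoms: none
Why: KN(SiMe3)2 removes a γ-proton of 20 to give the 1-oxido-2-alkoxybutadiene 21, fluoride strips the silyl group of 11 and expels triflate to release aryne 22, and the CH2 terminus (C4) of 21 bonds to the aryne carbon remote from the methoxy group while the aryl anion developing at the neighbouring carbon (C8a) adds to the former carbonyl carbon C1. The closest known reaction type is the anionic [4+2] annulation (formal Diels–Alder reaction) of arynes with dienolates and other 1-oxygenated dienes, followed by dehydrative aromatisation. Ring B is closed in this [4+2] mode, either in concert or as C4–C4a bond formation followed by a 6-exo-trig addition of the aryl anion to the ketone, and PPTS then ionises the doubly benzylic tertiary carbinol 23 so that loss of a C4 proton gives the naphthalene while the anhydrous medium spares the MOM acetal. The only new stereocentre, C1 of 23, is formed racemic and is erased on aromatisation, so nothing has to control it. The step needs regioselectivity, which is secured by the inductively withdrawing C8 methoxy group (it distorts the aryne so that the nucleophile bonds at the distal carbon and the charge settles beside oxygen) and by the enolate oxygen, which makes C4 and not C1 the nucleophilic end of the diene. The crowded surroundings of C1, with ring C on one side and the peri methoxy group on the other, are thus built by carbonyl addition and not by a hindered cross-coupling.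

**Step 10**
Reactants: 24 7-isopropoxy-1-(3,4-dimethoxyphenyl)-8-methoxy-2-(methoxymethoxy)naphthalene
Product: 27 4-(3,4-dimethoxyphenyl)-6-isopropoxy-5-methoxy-3-(methoxymethoxy)naphthalene-2-carbaldehyde (the C3-formyl derivative of 24), via naphthyllithium 25 (not isolated), via hemiaminal alkoxide 26 (not isolated)
Conditions: n-BuLi, TMEDA, THF, −78 → 0 °C; DMF, −78 °C → rt; aq. NH4Cl
Reagents that add atoms: N,N-dimethylformamide, CN(C)C=O
Why: Directed ortho-metalation and formylation: the MOM acetal, the strongest director in 24, chelates n-BuLi and, with C1 blocked, delivers it to C3, and the naphthyllithium adds to DMF to give a hemiaminal alkoxide that releases the aldehyde on work-up; the racemic carbinol carbon of 26 does not persist.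

**Step 11**
Reactants: 27 4-(3,4-dimethoxyphenyl)-6-isopropoxy-5-methoxy-3-(methoxymethoxy)naphthalene-2-carbaldehyde
Product: 29 vitrofolal B (4-(3,4-dimethoxyphenyl)-3,6-dihydroxy-5-methoxynaphthalene-2-carbaldehyde), via dichloroboryl ether 28 (not isolated)
Conditions: BCl3, CH2Cl2, −78 → 0 °C; then H2O
Reagents that add atoms: none
Why: Lewis-acid ether cleavage: BCl3 first cleaves the MOM acetal held in a chelate by the neighbouring aldehyde and then dealkylates the secondary isopropyl ether by an ionising pathway that the three methyl ethers, none of which is ortho to a carbonyl group, do not follow at or below 0 °C.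

**Compound list**

1 | vanillin (4-hydroxy-3-methoxybenzaldehyde) | COc1cc(C=O)ccc1O | starting material
2 | 4-isopropoxy-3-methoxybenzaldehyde | COc1cc(C=O)ccc1OC(C)C | intermediate
3 | 4-isopropoxy-3-methoxyphenyl formate | COc1cc(OC=O)ccc1OC(C)C | intermediate
4 | 4-isopropoxy-3-methoxyphenol | COc1cc(O)ccc1OC(C)C | intermediate
5 | 4-isopropoxy-3-methoxyphenyl N-isopropylcarbamate | COc1cc(OC(=O)NC(C)C)ccc1OC(C)C | intermediate
6 | 4-isopropoxy-3-methoxyphenyl N-(tert-butyldimethylsilyl)-N-isopropylcarbamate | COc1cc(OC(=O)N(C(C)C)[Si](C)(C)C(C)(C)C)ccc1OC(C)C | intermediate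
7 | 2-lithio derivative of 6 (lithium between the carbamate oxygen and the methoxy group) | COc1c([Li])c(OC(=O)N(C(C)C)[Si](C)(C)C(C)(C)C)ccc1OC(C)C | intermediate
8 | 4-isopropoxy-3-methoxy-2-(trimethylsilyl)phenyl N-(tert-butyldimethylsilyl)-N-isopropylcarbamate | COc1c([Si](C)(C)C)c(OC(=O)N(C(C)C)[Si](C)(C)C(C)(C)C)ccc1OC(C)C | intermediate
9 | 4-isopropoxy-3-methoxy-2-(trimethylsilyl)phenyl N-isopropylcarbamate | COc1c([Si](C)(C)C)c(OC(=O)NC(C)C)ccc1OC(C)C | intermediate
10 | 4-isopropoxy-3-methoxy-2-(trimethylsilyl)phenol (present as its DBU salt) | COc1c([Si](C)(C)C)c(O)ccc1OC(C)C | intermediate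
11 | 4-isopropoxy-3-methoxy-2-(trimethylsilyl)phenyl trifluoromethanesulfonate | COc1c(OC(C)C)ccc(OS(=O)(=O)C(F)(F)F)c1[Si](C)(C)C | intermediate
12 | 3',4'-dimethoxyacetophenone | CC(=O)c1ccc(OC)c(OC)c1 | starting material
13 | 2-(3,4-dimethoxyphenyl)-2,2-dimethoxyethan-1-ol | COc1ccc(C(OC)(OC)CO)cc1OC | intermediate
14 | 2-hydroxy-1-(3,4-dimethoxyphenyl)ethan-1-one | COc1ccc(C(=O)CO)cc1OC | intermediate
15 | 1-(3,4-dimethoxyphenyl)-2-(methoxymethoxy)ethan-1-one | COCOCC(=O)c1ccc(OC)c(OC)c1 | intermediate
16 | acetaldehyde | CC=O | starting material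
17 | lithium (Z)-1-(3,4-dimethoxyphenyl)-2-(methoxymethoxy)ethen-1-olate | COCO/C=C(\[O-])c1ccc(OC)c(OC)c1.[Li+] | intermediate
18 | lithium 4-(3,4-dimethoxyphenyl)-3-(methoxymethoxy)-4-oxobutan-2-olate (mixture of diastereomers, racemic) | CC([O-])C(OCOC)C(=O)c1ccc(OC)c(OC)c1.[Li+] | intermediate
19 | 4-(3,4-dimethoxyphenyl)-3-(methoxymethoxy)-4-oxobutan-2-yl methanesulfonate (mixture of diastereomers, racemic) | CC(OS(C)(=O)=O)C(OCOC)C(=O)c1ccc(OC)c(OC)c1 | intermediate
20 | (Z)-1-(3,4-dimethoxyphenyl)-2-(methoxymethoxy)but-2-en-1-one | C/C=C(\OCOC)C(=O)c1ccc(OC)c(OC)c1 | intermediate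
21 | potassium (1Z)-1-(3,4-dimethoxyphenyl)-2-(methoxymethoxy)buta-1,3-dien-1-olate | C=C/C(OCOC)=C(/[O-])c1ccc(OC)c(OC)c1.[K+] | intermediate
22 | 4-isopropoxy-3-methoxybenzyne (1,2-didehydro-4-isopropoxy-3-methoxybenzene) | COC1=C(OC(C)C)C=CC#C1 | intermediate
23 | 7-isopropoxy-1-(3,4-dimethoxyphenyl)-8-methoxy-2-(methoxymethoxy)-1,4-dihydronaphthalen-1-ol (racemic) | COCOC1=CCc2ccc(OC(C)C)c(OC)c2C1(O)c1ccc(OC)c(OC)c1 | intermediate
24 | 7-isopropoxy-1-(3,4-dimethoxyphenyl)-8-methoxy-2-(methoxymethoxy)naphthalene | COCOc1ccc2ccc(OC(C)C)c(OC)c2c1-c1ccc(OC)c(OC)c1 | intermediate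
25 | 3-lithio derivative of 24 | COCOc1c([Li])cc2ccc(OC(C)C)c(OC)c2c1-c1ccc(OC)c(OC)c1 | intermediate
26 | lithium (dimethylamino)[4-(3,4-dimethoxyphenyl)-6-isopropoxy-5-methoxy-3-(methoxymethoxy)naphthalen-2-yl]methanolate (racemic) | COCOc1c(C([O-])N(C)C)cc2ccc(OC(C)C)c(OC)c2c1-c1ccc(OC)c(OC)c1.[Li+] | intermediate
27 | 4-(3,4-dimethoxyphenyl)-6-isopropoxy-5-methoxy-3-(methoxymethoxy)naphthalene-2-carbaldehyde | COCOc1c(C=O)cc2ccc(OC(C)C)c(OC)c2c1-c1ccc(OC)c(OC)c1 | intermediate
28 | 1-(3,4-dimethoxyphenyl)-3-formyl-7-isopropoxy-8-methoxynaphthalen-2-yl dichloroborinate | ClB(Cl)Oc1c(C=O)cc2ccc(OC(C)C)c(OC)c2c1-c1ccc(OC)c(OC)c1 | intermediate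
29 | vitrofolal B (4-(3,4-dimethoxyphenyl)-3,6-dihydroxy-5-methoxynaphthalene-2-carbaldehyde) | COc1ccc(-c2c(O)c(C=O)cc3ccc(O)c(OC)c23)cc1OC | target

**Step count**

Total: 11 steps. Longest linear sequence: 8 steps (steps 1–5, then 9–11). The enone branch (steps 6–8) joins at step 9.

**Steps most likely to fail**

1. Step 9 (aryne annulation). The dienolate may be consumed by O-arylation, by attack on the sulfonyl group of the aryne precursor (triflyl transfer) or by Michael addition to unreacted enone. Residual amide base may add to the aryne, and the aryl anion may be protonated before it closes onto the ketone. Fallback (neutral Diels–Alder reaction of an isolated diene, so that strong base never meets the aryne precursor): it sets out from 20, which on deprotonation with KN(SiMe3)2 and O-silylation with TBSCl at −78 °C should give the silyl dienol ether (Z)-tert-butyl{[1-(3,4-dimethoxyphenyl)-2-(methoxymethoxy)buta-1,3-dien-1-yl]oxy}dimethylsilane F1. Cycloaddition of this diene with the aryne released from 11 by CsF in MeCN at rt should give tert-butyl{[7-isopropoxy-1-(3,4-dimethoxyphenyl)-8-methoxy-2-(methoxymethoxy)-1,4-dihydronaphthalen-1-yl]oxy}dimethylsilane F2, with the same regiochemistry because C4 remains the nucleophilic diene terminus. Catalytic acid (PPTS or a trace of TFA, CH2Cl2) should then expel the silanol and return to the route at 24.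

2. Step 10 (C3 lithiation and formylation). Metalation may be diverted to positions ortho to the methoxy groups of ring C, or may stall, so that mixtures of formylated products or unchanged material result. Fallback (electrophilic ortho-formylation of the free naphthol instead of directed metalation): it sets out from 24, whose MOM group should be removed by HCl in MeOH to give 7-isopropoxy-1-(3,4-dimethoxyphenyl)-8-methoxynaphthalen-2-ol F3. Magnesium-mediated ortho-formylation (MgCl2, Et3N, paraformaldehyde, MeCN, reflux; Casnati–Skattebøl reaction), for which C3 is the only free ortho position, should give 4-(3,4-dimethoxyphenyl)-3-hydroxy-6-isopropoxy-5-methoxynaphthalene-2-carbaldehyde F4. BCl3 in CH2Cl2 should then cleave the isopropyl ether, so that the fallback comes back to the route at 29.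

3. Step 11 (double dealkylation). The cleavage may overrun to the C8 methyl ether beside the freed C7 oxygen, or stop at the isopropyl ether once the MOM group has gone. Fallback (staged unmasking through an isolated intermediate, with a Brønsted acid for the acetal and a different, isopropyl-selective Lewis acid for the ether): it sets out from 27, which with HCl in MeOH at rt should give 4-(3,4-dimethoxyphenyl)-3-hydroxy-6-isopropoxy-5-methoxynaphthalene-2-carbaldehyde F5 (the same structure as F4). AlCl3 in CH2Cl2 at 0 °C → rt, a reagent known to dealkylate isopropyl aryl ethers in the presence of methyl aryl ethers, should then give 29.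

**Further compounds**

F1 | step 9 | (Z)-tert-butyl{[1-(3,4-dimethoxyphenyl)-2-(methoxymethoxy)buta-1,3-dien-1-yl]oxy}dimethylsilane | C=C/C(OCOC)=C(/O[Si](C)(C)C(C)(C)C)c1ccc(OC)c(OC)c1
F2 | step 9 | tert-butyl{[7-isopropoxy-1-(3,4-dimethoxyphenyl)-8-methoxy-2-(methoxymethoxy)-1,4-dihydronaphthalen-1-yl]oxy}dimethylsilane (racemic) | COCOC1=CCc2ccc(OC(C)C)c(OC)c2C1(O[Si](C)(C)C(C)(C)C)c1ccc(OC)c(OC)c1
F3 | step 10 | 7-isopropoxy-1-(3,4-dimethoxyphenyl)-8-methoxynaphthalen-2-ol | COc1ccc(-c2c(O)ccc3ccc(OC(C)C)c(OC)c23)cc1OC
F4 | step 10 | 4-(3,4-dimethoxyphenyl)-3-hydroxy-6-isopropoxy-5-methoxynaphthalene-2-carbaldehyde | COc1ccc(-c2c(O)c(C=O)cc3ccc(OC(C)C)c(OC)c23)cc1OC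
F5 | step 11 | 4-(3,4-dimethoxyphenyl)-3-hydroxy-6-isopropoxy-5-methoxynaphthalene-2-carbaldehyde | COc1ccc(-c2c(O)c(C=O)cc3ccc(OC(C)C)c(OC)c23)cc1OC
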